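**Numbering used throughout.** Germacranolide numbering: ring A is the ten-membered carbocycle C1–C10 (C10 carries methyl C14 and OH; C4 carries C15H2OAc); ring B is the lactone O–C6–C7–C11–C12 with exocyclic methylene C13; the O8 acyl group is C1'–C5'. The target 35 is (2R,5S,6S,7R,8R,10S), 3Z, 2'Z.

## The problem

The target is a germacranolide: ring A holds one Z trisubstituted alkene (C3=C4) and is trans-fused across C6–C7 to an α-methylene-γ-butyrolactone (ring B). Six stereocenters must be set: the contiguous tetrad C5–C8 and the skipped triol C8/C10/C2. C10 is a tertiary carbinol flanked by two methylene groups, so no neighbouring center can set it by induction. By contrast C8 can direct C7, C7 directs C6 through a cyclic transition state, and C6 can direct C5. A ten-membered ring is slow to close, so the closure should create functionality and stereocenters at the same time. Five oxygens must be told apart: acetates on O5 and O15, free hydroxyls on O2 and O10, and a (Z)-2-(acetoxymethyl)but-2-enoate on O8. The exo-methylene lactone, the Z acyl group (Z to E isomerisation, SN2' loss of acetate), the allylic acetates and any β-oxygenated carbonyl around C10 will not survive strong base, hydride or zerovalent palladium late in the route.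

The feature that the plan exploits: C5 and C6 are two adjacent carbinol carbons of ring A that lie between an alkenyl carbon (C4) and an allylic carbon (C7) carrying the acrylate unit C11(=C13)–C12, and the C6–C7 bond belongs to both ring A and ring B. C5–C6 is therefore a glyoxal unit captured by an alkenyl metal at C4 and a 2-carboxyallyl metal at C7. What remains, C7–C8(O)–C9–C10(CH3)(OH)–C1–C2(O)–C3, is 3-hydroxy-3-methylglutarate with one alkyne added to each carbonyl carbon.

## Retrosynthesis

**35 back to 25 (end game).** The O8–C1' ester bond is cut last but one (34 from 27 and acid 32), because the Z acyl group is the most fragile part of the molecule; the final step only removes silicon from O2 and O10. The two acetates are cut together (26 from 25): in 25 only O5–H and O15–H are free, so one acetylation distinguishes them from O2, O8 and O10 without further protecting-group traffic. Removing the C8 silyl ether of 26 gives 27. The forward reactions must be mild acylations and an acidic fluoride deprotection.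

**25 back to 21 and 22 (key disconnection).** Three bonds are cut: C4–C5, C6–C7 and the lactone bond O6–C12. This returns the open-chain bromide/iodide 21 and glyoxal 22. Closing ring A at C3=C4 or at C6–C7 alone would demand a precursor that already holds every stereocenter; here the precursor has no ring and no stereocenter at C5, C6 or C7. The forward reaction must activate the allylic bromide before the alkenyl iodide, add once to glyoxal, and relay stereochemistry C8 to C7 to C6 to C5.

**21 back to 13 and 14 (allyl bromide arm).** The C11–C13 bond is cut to formaldehyde (19 from alkynoate 17), and C7–C8 to methyl propiolate 14 and aldehyde 13 (giving 16, silylated to 17). Bromide 20 and its deprotected form 21 follow from 19. A Morita–Baylis–Hillman route would need a C7 aldehyde, one carbon more than the glutarate core supplies. The forward steps must set C8 by reagent control and add hydride only to C7.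

**13 back to 4 and 5 (iodoalkene arm).** The C4–I bond and C3–H come from trans-hydroalumination/iodination of propargylic alcohol 8 (giving diol 10, then 12 and aldehyde 13). C2–C3 is cut to the acetylide of 5 and Weinreb amide 4 (ketone 7, reduced to 8). The same hydride step converts the untouched ester terminus into the C8 carbinol carbon, so no separate reduction is needed. The forward steps must set C2 by reagent control and place iodine cis to C2.

**4 back to 1 (C10).** Amide 4 comes from half-ester 2, and 2 from prochiral diester 1 by enzymatic desymmetrisation. This is the only disconnection that sets C10 without relying on a methyl-versus-methylene distinction.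

**32 back to 28 (side chain).** C2'–C5' is cut to formaldehyde and methyl but-2-ynoate 28 (via 30), using the same hydroalumination/hydroxymethylation as in the allyl bromide arm; syn addition gives the Z geometry.

## Roads not taken

**Alternative 1:** Ring-closing metathesis at C3=C4 (the most obvious cut). The diene A1, which already carries ring B and all six stereocenters, would be closed with a second-generation Grubbs catalyst. The alkene to be formed is trisubstituted and flanked by two oxygenated allylic carbons in a ten-membered ring, the exo-methylene lactone is a competing olefin, and the Z geometry is not enforced. The ring closure would also solve nothing but the ring: every stereocenter and the lactone have to be built on the open chain first.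

**Alternative 2:** Intramolecular Barbier allylation/lactonisation at C6–C7, the usual germacranolide closure. The aldehyde–allylic bromide A2 would be treated with CrCl2. It closes both rings, but it needs C5 set beforehand on an α-silyloxy-β,γ-unsaturated aldehyde that epimerises easily. C6 and C7 would form under ring control with C5 already fixed, and the Felkin–Anh preference of such an aldehyde opposes the required 5,6-syn relation. Three orthogonal protecting-group classes and about three more steps are needed. In the chosen plan the same bond is formed outside the ring on an achiral dialdehyde.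

**Alternative 3:** Furan dearomatisation. 3-Furanmethanol would supply C2–C3–C4(C15)–C5 as a 2,5-bridged furanophane A3; oxidative ring opening would give the Z-enedione A4, and two carbonyl reductions would follow. The Z geometry comes free, but the bridged furan in a ten-membered ring is strained. Both C2 and C5 must then be set by reduction, with no reliable control at C2: the tertiary C10 carbinol gives poor 1,3-induction. The enedione also invites transannular oxa-Michael addition of O10 to C3.

Key step: step 14

Assumption: pig liver esterase cleaves the pro-R ester arm of 1, so that 2 is the (S)-half-ester; this sense is taken as given.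

## Route

Step 1
Reactants: 1 dimethyl 3-hydroxy-3-methylpentanedioate
Product: 2 (3S)-3-hydroxy-5-methoxy-3-methyl-5-oxopentanoic acid
Conditions: pig liver esterase, pH 8 phosphate buffer, NaOH (pH-stat), 25 °C; then HCl
Reagents that add atoms: water (O)
Why: Enzymatic desymmetrisation of a prochiral diester; the esterase distinguishes the enantiotopic ester arms and so sets C10, the quaternary carbinol that no neighbouring stereocenter could control.

Step 2
Reactants: 2 (3S)-3-hydroxy-5-methoxy-3-methyl-5-oxopentanoic acid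
Product: 3 methyl (3S)-3-hydroxy-5-[methoxy(methyl)amino]-3-methyl-5-oxopentanoate
Conditions: MeNH(OMe)·HCl, EDC·HCl, HOBt (cat.), N-methylmorpholine, CH2Cl2, 0 °C → rt
Reagents that add atoms: N,O-dimethylhydroxylamine hydrochloride (CNOC.Cl)
Why: Carbodiimide amidation (Weinreb amide formation) of the only free carboxyl group; the methyl ester is inert and the tertiary alcohol is too hindered to be acylated.

Step 3
Reactants: 3 methyl (3S)-3-hydroxy-5-[methoxy(methyl)amino]-3-methyl-5-oxopentanoate
Product: 4 methyl (3S)-5-[methoxy(methyl)amino]-3-methyl-5-oxo-3-(triethylsilyloxy)pentanoate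
Conditions: Et3SiOTf, 2,6-lutidine, CH2Cl2, −78 → 0 °C
Reagents that add atoms: triethylsilyl trifluoromethanesulfonate (CC[Si](CC)(CC)OS(=O)(=O)C(F)(F)F)
Why: Silylation of a tertiary alcohol with a silyl triflate; the ether blocks retro-aldol cleavage and oxa-Michael addition once C2 and C8 become carbonyl carbons.

Step 4
Reactants: 4 methyl (3S)-5-[methoxy(methyl)amino]-3-methyl-5-oxo-3-(triethylsilyloxy)pentanoate; 5 1-methoxy-4-[(prop-2-yn-1-yloxy)methyl]benzene
Product: 7 methyl (3S)-8-[(4-methoxybenzyl)oxy]-3-methyl-5-oxo-3-(triethylsilyloxy)oct-6-ynoate, via lithium acetylide 6 (not isolated)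
Conditions: 5, n-BuLi, THF, −78 °C; then 4, −78 → −40 °C; aq. NH4Cl
Reagents that add atoms: none
Why: Acylation of an alkynyllithium by a Weinreb amide; the chelated tetrahedral adduct stops at the ketone, and at −78 °C the unactivated methyl ester should not be attacked.

Step 5
Reactants: 7 methyl (3S)-8-[(4-methoxybenzyl)oxy]-3-methyl-5-oxo-3-(triethylsilyloxy)oct-6-ynoate
Product: 8 methyl (3S,5R)-5-hydroxy-8-[(4-methoxybenzyl)oxy]-3-methyl-3-(triethylsilyloxy)oct-6-ynoate
Conditions: Ru(p-cymene)[(R,R)-TsDPEN] (1 mol %), i-PrOH, rt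
Reagents that add atoms: none
Why: Noyori asymmetric transfer hydrogenation of an alkynyl ketone; the catalyst reads alkyne against methylene and sets C2 (R) by reagent control ((R,R) ligand by analogy with simple alkynyl ketones; the antipode is used if the sense proves opposite).

Step 6
Reactants: 8 methyl (3S,5R)-5-hydroxy-8-[(4-methoxybenzyl)oxy]-3-methyl-3-(triethylsilyloxy)oct-6-ynoate
Product: 10 (2Z,4R,6R)-2-iodo-1-[(4-methoxybenzyl)oxy]-6-methyl-6-(triethylsilyloxy)oct-2-ene-4,8-diol, via cyclic alkenylaluminate 9 (not isolated)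
Conditions: NaAlH2(OCH2CH2OMe)2 (4 equiv), THF, 0 °C → rt; then I2, THF, −78 → 0 °C
Reagents that add atoms: iodine ([I][I])
Why: Hydroxyl-directed trans-hydroalumination of a propargylic alcohol and iodinolysis: hydride goes to C3 and aluminium to C4 inside the five-membered alkoxyaluminate 9, so iodine ends cis to C2 (the later Z C3=C4 bond with C2 and C5 cis). The same reagent reduces the methyl ester to the C8 primary alcohol.

Step 7
Reactants: 10 (2Z,4R,6R)-2-iodo-1-[(4-methoxybenzyl)oxy]-6-methyl-6-(triethylsilyloxy)oct-2-ene-4,8-diol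
Product: 12 (2Z,4R,6R)-4-(tert-butyldimethylsilyloxy)-2-iodo-1-[(4-methoxybenzyl)oxy]-6-methyl-6,8-bis(triethylsilyloxy)oct-2-ene, via C8 triethylsilyl ether 11 (not isolated)
Conditions: Et3SiCl (1.05 equiv), imidazole, CH2Cl2, −40 °C; then t-BuMe2SiOTf, 2,6-lutidine, −40 → 0 °C
Reagents that add atoms: chlorotriethylsilane (CC[Si](Cl)(CC)CC); tert-butyldimethylsilyl trifluoromethanesulfonate (CC(C)(C)[Si](C)(C)OS(=O)(=O)C(F)(F)F)
Why: Kinetic silylation: the primary alcohol takes the triethylsilyl group at low temperature, then the hindered allylic alcohol is silylated by the silyl triflate; O2 thus carries the robust group that is removed last.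

Step 8
Reactants: 12 (2Z,4R,6R)-4-(tert-butyldimethylsilyloxy)-2-iodo-1-[(4-methoxybenzyl)oxy]-6-methyl-6,8-bis(triethylsilyloxy)oct-2-ene
Product: 13 (3S,5R,6Z)-5-(tert-butyldimethylsilyloxy)-7-iodo-8-[(4-methoxybenzyl)oxy]-3-methyl-3-(triethylsilyloxy)oct-6-enal
Conditions: (COCl)2, DMSO, CH2Cl2, −78 → −40 °C; then Et3N, −78 → 0 °C
Reagents that add atoms: none
Why: Swern oxidation applied directly to a primary triethylsilyl ether: the chlorosulfonium salt cleaves the least hindered Si–O bond and the alkoxysulfonium ion collapses to the aldehyde, while the secondary tert-butyldimethylsilyl and tertiary triethylsilyl ethers should remain.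

Step 9
Reactants: 13 (3S,5R,6Z)-5-(tert-butyldimethylsilyloxy)-7-iodo-8-[(4-methoxybenzyl)oxy]-3-methyl-3-(triethylsilyloxy)oct-6-enal; 14 methyl prop-2-ynoate
Product: 16 methyl (4R,6R,8R,9Z)-8-(tert-butyldimethylsilyloxy)-4-hydroxy-10-iodo-11-[(4-methoxybenzyl)oxy]-6-methyl-6-(triethylsilyloxy)undec-9-en-2-ynoate, via alkynylzinc 15 (not isolated)
Conditions: 14, Me2Zn, (S,S)-ProPhenol (20 mol %), Ph3PO (40 mol %), toluene, 0 °C; then 13, 0 → 4 °C
Reagents that add atoms: none
Why: Catalytic enantioselective addition of a zinc acetylide to an aldehyde (dinuclear zinc–ProPhenol catalyst); C8 (R) is set by the ligand (the antipode that gives the R carbinol is taken), and Me2Zn does not touch the alkenyl iodide.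

Step 10
Reactants: 16 methyl (4R,6R,8R,9Z)-8-(tert-butyldimethylsilyloxy)-4-hydroxy-10-iodo-11-[(4-methoxybenzyl)oxy]-6-methyl-6-(triethylsilyloxy)undec-9-en-2-ynoate
Product: 17 methyl (4R,6S,8R,9Z)-8-(tert-butyldimethylsilyloxy)-10-iodo-11-[(4-methoxybenzyl)oxy]-6-methyl-4,6-bis(triethylsilyloxy)undec-9-en-2-ynoate
Conditions: Et3SiCl, imidazole, DMAP (cat.), CH2Cl2, 0 °C → rt
Reagents that add atoms: chlorotriethylsilane (CC[Si](Cl)(CC)CC)
Why: Silylation of a secondary propargylic alcohol; the ether keeps O8 from lactonising onto the cis ester formed next and is the group that is later removed first.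

Step 11
Reactants: 17 methyl (4R,6S,8R,9Z)-8-(tert-butyldimethylsilyloxy)-10-iodo-11-[(4-methoxybenzyl)oxy]-6-methyl-4,6-bis(triethylsilyloxy)undec-9-en-2-ynoate
Product: 19 methyl (2Z,4R,6R,8R,9Z)-8-(tert-butyldimethylsilyloxy)-2-(hydroxymethyl)-10-iodo-11-[(4-methoxybenzyl)oxy]-6-methyl-4,6-bis(triethylsilyloxy)undeca-2,9-dienoate, via alkenylalane 18 (not isolated)
Conditions: i-Bu2AlH, HMPA, THF, 0 °C; then CH2O (gas), 0 °C → rt
Reagents that add atoms: formaldehyde (C=O)
Why: Conjugate hydroalumination of an alkynoate with aldehyde trapping (reductive aldol, vinylalumination): hydride adds to C7 and the α-aluminio acrylate 18 is trapped at C11 by formaldehyde; syn addition puts C8 cis to the ester. With HMPA the ester carbonyl should not be reduced, and the alkenyl iodide is inert.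

Step 12
Reactants: 19 methyl (2Z,4R,6R,8R,9Z)-8-(tert-butyldimethylsilyloxy)-2-(hydroxymethyl)-10-iodo-11-[(4-methoxybenzyl)oxy]-6-methyl-4,6-bis(triethylsilyloxy)undeca-2,9-dienoate
Product: 20 methyl (2E,4R,6R,8R,9Z)-2-(bromomethyl)-8-(tert-butyldimethylsilyloxy)-10-iodo-11-[(4-methoxybenzyl)oxy]-6-methyl-4,6-bis(triethylsilyloxy)undeca-2,9-dienoate
Conditions: CBr4, PPh3, CH2Cl2, −20 → 0 °C
Reagents that add atoms: tetrabromomethane (BrC(Br)(Br)Br)
Why: Appel reaction of a primary allylic alcohol (SN2 at C13); it gives the 2-(bromomethyl)acrylate with C8 trans to the bromomethyl group, the geometry wanted in the allylchromium (which would in any case equilibrate).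

Step 13
Reactants: 20 methyl (2E,4R,6R,8R,9Z)-2-(bromomethyl)-8-(tert-butyldimethylsilyloxy)-10-iodo-11-[(4-methoxybenzyl)oxy]-6-methyl-4,6-bis(triethylsilyloxy)undeca-2,9-dienoate
Product: 21 methyl (2E,4R,6R,8R,9Z)-2-(bromomethyl)-8-(tert-butyldimethylsilyloxy)-11-hydroxy-10-iodo-6-methyl-4,6-bis(triethylsilyloxy)undeca-2,9-dienoate
Conditions: DDQ, CH2Cl2–pH 7 buffer, 0 °C
Reagents that add atoms: none
Why: Oxidative cleavage of a 4-methoxybenzyl ether by DDQ; silyl ethers, the allylic bromide and both alkenes are inert, and the free C15 hydroxyl is tolerated by organochromium reagents and is acetylated with O5 later.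

Step 14
Reactants: 21 methyl (2E,4R,6R,8R,9Z)-2-(bromomethyl)-8-(tert-butyldimethylsilyloxy)-11-hydroxy-10-iodo-6-methyl-4,6-bis(triethylsilyloxy)undeca-2,9-dienoate; 22 ethanedial (glyoxal)
Product: 25 (2R,5S,6S,7S,8R,10S)-2-(tert-butyldimethylsilyloxy)-5,15-dihydroxy-8,10-bis(triethylsilyloxy)germacra-3Z,11(13)-dien-12,6-olide, via formyl alkoxide 23 (not isolated), via ring A diol ester 24 (not isolated)
Conditions: a) CrCl2, 22 (5 equiv, monomer), THF, 0 °C, slow addition of 21; b) excess 22 removed in vacuo; c) CrCl2, NiCl2 (2 mol %), DMSO–THF, 0.003 M, rt; d) aq. NH4Cl, then PPTS, CH2Cl2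
Reagents that add atoms: none
Why: Proposed new method: two organochromium additions are run in sequence on the two formyl groups of one dialdehyde, argued from the known order of reactivity toward divalent chromium (allylic bromides insert without nickel, alkenyl iodides only with nickel catalysis); the closest known reactions are the Barbier-type 2-(alkoxycarbonyl)allylation/lactonisation of aldehydes and the Nozaki–Hiyama–Kishi macrocyclisation. In stage a the allylchromium from 21 adds through C7 to one formyl group of glyoxal (excess dialdehyde and slow addition of 21 suppress double allylation) to give the chromium alkoxide 23, while the alkenyl iodide is untouched because no nickel is present. C8 sits trans to the chromium-bearing methylene and therefore equatorial in the six-membered chair transition state, so C6–O and C7–C8 come out anti, which is the trans fusion of ring B. The C7 face is set by C8: allylic 1,3-strain with the cis ester holds the C8–H bond in the allyl plane, and the aldehyde bonds anti to the C9 methylene, the larger and better donor substituent. In stage c the C4 iodide is converted by NiCl2/CrCl2 into the alkenylchromium, which adds to the remaining formyl carbon C5 and closes ring A by C4–C5 bond formation (10-exo-trig attack on the carbonyl, alkene geometry retained) to give 24. C5 is controlled by the C6 alkoxide still bound to trivalent chromium: five-membered chelation of the formyl oxygen and attack anti to C7, which is also the unstrained ring torsion, give the 5,6-syn diol. On acidic work-up the C6 hydroxyl closes ring B by 5-exo-trig attack on the C12 ester (O5 could only give a six-membered lactone) to give 25. The step needs allyl-before-alkenyl activation (secured by the two different halides and by withholding nickel), mono-addition to glyoxal (excess and inverse addition) and intra- over intermolecular alkenylation (high dilution).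

Step 15
Reactants: 25 (2R,5S,6S,7S,8R,10S)-2-(tert-butyldimethylsilyloxy)-5,15-dihydroxy-8,10-bis(triethylsilyloxy)germacra-3Z,11(13)-dien-12,6-olide
Product: 26 (2R,5S,6S,7S,8R,10S)-5,15-diacetoxy-2-(tert-butyldimethylsilyloxy)-8,10-bis(triethylsilyloxy)germacra-3Z,11(13)-dien-12,6-olide
Conditions: Ac2O, pyridine, DMAP (cat.), CH2Cl2, 0 °C → rt
Reagents that add atoms: acetic anhydride (CC(=O)OC(C)=O)
Why: Acylation of a primary and a secondary allylic alcohol with nucleophilic catalysis; every other oxygen is silylated or part of the lactone, so only O5 and O15 react.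

Step 16
Reactants: 26 (2R,5S,6S,7S,8R,10S)-5,15-diacetoxy-2-(tert-butyldimethylsilyloxy)-8,10-bis(triethylsilyloxy)germacra-3Z,11(13)-dien-12,6-olide
Product: 27 (2R,5S,6S,7R,8R,10R)-5,15-diacetoxy-2-(tert-butyldimethylsilyloxy)-8-hydroxy-10-(triethylsilyloxy)germacra-3Z,11(13)-dien-12,6-olide
Conditions: PPTS, MeOH–CH2Cl2, 0 °C
Reagents that add atoms: none
Why: Acid-catalysed methanolysis of silyl ethers in order of lability: the secondary triethylsilyl ether at C8 should go before the tertiary one at C10 and well before the tert-butyldimethylsilyl ether at C2. Partial loss of the C10 group would do no harm, since a tertiary alcohol is not acylated in step 20.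

Step 17
Reactants: 28 methyl but-2-ynoate
Product: 30 methyl (2Z)-2-(hydroxymethyl)but-2-enoate, via alkenylalane 29 (not isolated)
Conditions: i-Bu2AlH, HMPA, THF, 0 °C; then CH2O (gas), 0 °C → rt
Reagents that add atoms: formaldehyde (C=O)
Why: The same vinylalumination as in step 11 on the parent alkynoate: syn hydroalumination and trapping with formaldehyde put the methyl group cis to the ester, which is the Z geometry of the target side chain.

Step 18
Reactants: 30 methyl (2Z)-2-(hydroxymethyl)but-2-enoate
Product: 31 (2Z)-2-(hydroxymethyl)but-2-enoic acid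
Conditions: LiOH, THF–H2O, 0 °C → rt; then HCl to pH 3
Reagents that add atoms: lithium hydroxide ([Li+].[OH-])
Why: Saponification of a methyl ester at low temperature; the trisubstituted Z alkene should not isomerise under these conditions.

Step 19
Reactants: 31 (2Z)-2-(hydroxymethyl)but-2-enoic acid
Product: 32 (2Z)-2-(acetoxymethyl)but-2-enoic acid
Conditions: Ac2O, pyridine, CH2Cl2, 0 °C; aqueous work-up
Reagents that add atoms: acetic anhydride (CC(=O)OC(C)=O)
Why: O-Acetylation of the primary allylic alcohol; any mixed anhydride formed at the carboxyl group is hydrolysed on aqueous work-up.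

Step 20
Reactants: 27 (2R,5S,6S,7R,8R,10R)-5,15-diacetoxy-2-(tert-butyldimethylsilyloxy)-8-hydroxy-10-(triethylsilyloxy)germacra-3Z,11(13)-dien-12,6-olide; 32 (2Z)-2-(acetoxymethyl)but-2-enoic acid
Product: 34 (2R,5S,6S,7R,8R,10R)-5,15-diacetoxy-8-{[(2Z)-2-(acetoxymethyl)but-2-enoyl]oxy}-2-(tert-butyldimethylsilyloxy)-10-(triethylsilyloxy)germacra-3Z,11(13)-dien-12,6-olide, via mixed anhydride 33 (not isolated)
Conditions: 32, 2,4,6-trichlorobenzoyl chloride, Et3N, toluene, rt; then 27, DMAP, rt
Reagents that add atoms: none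
Why: Yamaguchi esterification: DMAP attacks the less hindered enoyl carbonyl of the mixed anhydride 33 and passes the acyl group to O8, the only free secondary hydroxyl; a short reaction time at room temperature is meant to outrun Z to E isomerisation.

Step 21
Reactants: 34 (2R,5S,6S,7R,8R,10R)-5,15-diacetoxy-8-{[(2Z)-2-(acetoxymethyl)but-2-enoyl]oxy}-2-(tert-butyldimethylsilyloxy)-10-(triethylsilyloxy)germacra-3Z,11(13)-dien-12,6-olide
Product: 35 (2R,5S,6S,7R,8R,10S)-5,15-diacetoxy-8-{[(2Z)-2-(acetoxymethyl)but-2-enoyl]oxy}-2,10-dihydroxygermacra-3Z,11(13)-dien-12,6-olide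
Conditions: HF·pyridine, pyridine, THF, 0 °C → rt
Reagents that add atoms: none
Why: Fluoride cleavage of the two remaining silyl ethers under buffered acidic conditions; the acetates, the allylic acetate of the side chain and the α-methylene lactone should not react, and no stereocenter is touched.

## Compound list

1 | dimethyl 3-hydroxy-3-methylpentanedioate | COC(=O)CC(C)(O)CC(=O)OC | starting material
2 | (3S)-3-hydroxy-5-methoxy-3-methyl-5-oxopentanoic acid | OC(=O)C[C@](C)(O)CC(=O)OC | intermediate
3 | methyl (3S)-3-hydroxy-5-[methoxy(methyl)amino]-3-methyl-5-oxopentanoate | CON(C)C(=O)C[C@](C)(O)CC(=O)OC | intermediate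
4 | methyl (3S)-5-[methoxy(methyl)amino]-3-methyl-5-oxo-3-(triethylsilyloxy)pentanoate | CON(C)C(=O)C[C@](C)(O[Si](CC)(CC)CC)CC(=O)OC | intermediate
5 | 1-methoxy-4-[(prop-2-yn-1-yloxy)methyl]benzene | C#CCOCc1ccc(OC)cc1 | starting material
6 | {3-[(4-methoxybenzyl)oxy]prop-1-yn-1-yl}lithium | [Li]C#CCOCc1ccc(OC)cc1 | intermediate
7 | methyl (3S)-8-[(4-methoxybenzyl)oxy]-3-methyl-5-oxo-3-(triethylsilyloxy)oct-6-ynoate | COc1ccc(COCC#CC(=O)C[C@](C)(O[Si](CC)(CC)CC)CC(=O)OC)cc1 | intermediate
8 | methyl (3S,5R)-5-hydroxy-8-[(4-methoxybenzyl)oxy]-3-methyl-3-(triethylsilyloxy)oct-6-ynoate | COc1ccc(COCC#C[C@H](O)C[C@](C)(O[Si](CC)(CC)CC)CC(=O)OC)cc1 | intermediate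
9 | sodium alkenyl(alkoxy)aluminate from 8 (five-membered ring Al–O2–C2–C3=C4; C8 written as the alcohol) | COc1ccc(COCC2=C[C@@H](C[C@](C)(O[Si](CC)(CC)CC)CCO)O[Al-]2(OCCOC)OCCOC)cc1.[Na+] | intermediate
10 | (2Z,4R,6R)-2-iodo-1-[(4-methoxybenzyl)oxy]-6-methyl-6-(triethylsilyloxy)oct-2-ene-4,8-diol | COc1ccc(COC/C(I)=C/[C@H](O)C[C@](C)(O[Si](CC)(CC)CC)CCO)cc1 | intermediate
11 | (2Z,4R,6R)-2-iodo-1-[(4-methoxybenzyl)oxy]-6-methyl-6,8-bis(triethylsilyloxy)oct-2-en-4-ol | COc1ccc(COC/C(I)=C/[C@H](O)C[C@](C)(O[Si](CC)(CC)CC)CCO[Si](CC)(CC)CC)cc1 | intermediate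
12 | (2Z,4R,6R)-4-(tert-butyldimethylsilyloxy)-2-iodo-1-[(4-methoxybenzyl)oxy]-6-methyl-6,8-bis(triethylsilyloxy)oct-2-ene | COc1ccc(COC/C(I)=C/[C@H](O[Si](C)(C)C(C)(C)C)C[C@](C)(O[Si](CC)(CC)CC)CCO[Si](CC)(CC)CC)cc1 | intermediate
13 | (3S,5R,6Z)-5-(tert-butyldimethylsilyloxy)-7-iodo-8-[(4-methoxybenzyl)oxy]-3-methyl-3-(triethylsilyloxy)oct-6-enal | COc1ccc(COC/C(I)=C/[C@H](O[Si](C)(C)C(C)(C)C)C[C@](C)(O[Si](CC)(CC)CC)CC=O)cc1 | intermediate
14 | methyl prop-2-ynoate | C#CC(=O)OC | starting material
15 | methyl 3-(methylzincio)prop-2-ynoate | C[Zn]C#CC(=O)OC | intermediate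
16 | methyl (4R,6R,8R,9Z)-8-(tert-butyldimethylsilyloxy)-4-hydroxy-10-iodo-11-[(4-methoxybenzyl)oxy]-6-methyl-6-(triethylsilyloxy)undec-9-en-2-ynoate | COc1ccc(COC/C(I)=C/[C@H](O[Si](C)(C)C(C)(C)C)C[C@](C)(O[Si](CC)(CC)CC)C[C@@H](O)C#CC(=O)OC)cc1 | intermediate
17 | methyl (4R,6S,8R,9Z)-8-(tert-butyldimethylsilyloxy)-10-iodo-11-[(4-methoxybenzyl)oxy]-6-methyl-4,6-bis(triethylsilyloxy)undec-9-en-2-ynoate | COc1ccc(COC/C(I)=C/[C@H](O[Si](C)(C)C(C)(C)C)C[C@](C)(O[Si](CC)(CC)CC)C[C@@H](O[Si](CC)(CC)CC)C#CC(=O)OC)cc1 | intermediate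
18 | C11-diisobutylaluminio enoate from 17 (C8 cis to the ester) | COc1ccc(COC/C(I)=C/[C@H](O[Si](C)(C)C(C)(C)C)C[C@](C)(O[Si](CC)(CC)CC)C[C@@H](O[Si](CC)(CC)CC)/C=C(/[Al](CC(C)C)CC(C)C)C(=O)OC)cc1 | intermediate
19 | methyl (2Z,4R,6R,8R,9Z)-8-(tert-butyldimethylsilyloxy)-2-(hydroxymethyl)-10-iodo-11-[(4-methoxybenzyl)oxy]-6-methyl-4,6-bis(triethylsilyloxy)undeca-2,9-dienoate | COc1ccc(COC/C(I)=C/[C@H](O[Si](C)(C)C(C)(C)C)C[C@](C)(O[Si](CC)(CC)CC)C[C@@H](O[Si](CC)(CC)CC)/C=C(/CO)C(=O)OC)cc1 | intermediate
20 | methyl (2E,4R,6R,8R,9Z)-2-(bromomethyl)-8-(tert-butyldimethylsilyloxy)-10-iodo-11-[(4-methoxybenzyl)oxy]-6-methyl-4,6-bis(triethylsilyloxy)undeca-2,9-dienoate | COc1ccc(COC/C(I)=C/[C@H](O[Si](C)(C)C(C)(C)C)C[C@](C)(O[Si](CC)(CC)CC)C[C@@H](O[Si](CC)(CC)CC)/C=C(/CBr)C(=O)OC)cc1 | intermediate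
21 | methyl (2E,4R,6R,8R,9Z)-2-(bromomethyl)-8-(tert-butyldimethylsilyloxy)-11-hydroxy-10-iodo-6-methyl-4,6-bis(triethylsilyloxy)undeca-2,9-dienoate | OC/C(I)=C/[C@H](O[Si](C)(C)C(C)(C)C)C[C@](C)(O[Si](CC)(CC)CC)C[C@@H](O[Si](CC)(CC)CC)/C=C(/CBr)C(=O)OC | intermediate
22 | ethanedial (glyoxal) | O=CC=O | starting material
23 | open-chain allylation adduct, present as its chromium alkoxide and drawn as the alcohol: C6–OH, C5 formyl, C4 iodide, C12 methyl ester (C2 R, C6 S, C7 S, C8 R, C10 R) | OC/C(I)=C/[C@H](O[Si](C)(C)C(C)(C)C)C[C@](C)(O[Si](CC)(CC)CC)C[C@@H](O[Si](CC)(CC)CC)[C@H]([C@H](O)C=O)C(=C)C(=O)OC | intermediate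
24 | ring A 5,6-diol with open C12 methyl ester, drawn as the diol (C2 R, C5 S, C6 S, C7 S, C8 R, C10 S; 3Z) | OC/C1=C/[C@H](O[Si](C)(C)C(C)(C)C)C[C@](C)(O[Si](CC)(CC)CC)C[C@@H](O[Si](CC)(CC)CC)[C@H]([C@H](O)[C@H]1O)C(=C)C(=O)OC | intermediate
25 | (2R,5S,6S,7S,8R,10S)-2-(tert-butyldimethylsilyloxy)-5,15-dihydroxy-8,10-bis(triethylsilyloxy)germacra-3Z,11(13)-dien-12,6-olide | C=C1C(=O)O[C@H]2[C@H]1[C@H](O[Si](CC)(CC)CC)C[C@@](C)(O[Si](CC)(CC)CC)C[C@@H](O[Si](C)(C)C(C)(C)C)/C=C(/CO)[C@@H]2O | intermediate
26 | (2R,5S,6S,7S,8R,10S)-5,15-diacetoxy-2-(tert-butyldimethylsilyloxy)-8,10-bis(triethylsilyloxy)germacra-3Z,11(13)-dien-12,6-olide | C=C1C(=O)O[C@H]2[C@H]1[C@H](O[Si](CC)(CC)CC)C[C@@](C)(O[Si](CC)(CC)CC)C[C@@H](O[Si](C)(C)C(C)(C)C)/C=C(/COC(C)=O)[C@@H]2OC(C)=O | intermediate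
27 | (2R,5S,6S,7R,8R,10R)-5,15-diacetoxy-2-(tert-butyldimethylsilyloxy)-8-hydroxy-10-(triethylsilyloxy)germacra-3Z,11(13)-dien-12,6-olide | C=C1C(=O)O[C@H]2[C@H]1[C@H](O)C[C@@](C)(O[Si](CC)(CC)CC)C[C@@H](O[Si](C)(C)C(C)(C)C)/C=C(/COC(C)=O)[C@@H]2OC(C)=O | intermediate
28 | methyl but-2-ynoate | CC#CC(=O)OC | starting material
29 | methyl (2E)-2-(diisobutylaluminio)but-2-enoate | C/C=C(/[Al](CC(C)C)CC(C)C)C(=O)OC | intermediate
30 | methyl (2Z)-2-(hydroxymethyl)but-2-enoate | C/C=C(/CO)C(=O)OC | intermediate
31 | (2Z)-2-(hydroxymethyl)but-2-enoic acid | C/C=C(/CO)C(=O)O | intermediate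
32 | (2Z)-2-(acetoxymethyl)but-2-enoic acid | C/C=C(/COC(C)=O)C(=O)O | intermediate
33 | (2Z)-2-(acetoxymethyl)but-2-enoic 2,4,6-trichlorobenzoic anhydride | C/C=C(/COC(C)=O)C(=O)OC(=O)c1c(Cl)cc(Cl)cc1Cl | intermediate
34 | (2R,5S,6S,7R,8R,10R)-5,15-diacetoxy-8-{[(2Z)-2-(acetoxymethyl)but-2-enoyl]oxy}-2-(tert-butyldimethylsilyloxy)-10-(triethylsilyloxy)germacra-3Z,11(13)-dien-12,6-olide | C=C1C(=O)O[C@H]2[C@H]1[C@H](OC(=O)/C(=C\C)COC(C)=O)C[C@@](C)(O[Si](CC)(CC)CC)C[C@@H](O[Si](C)(C)C(C)(C)C)/C=C(/COC(C)=O)[C@@H]2OC(C)=O | intermediate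
35 | (2R,5S,6S,7R,8R,10S)-5,15-diacetoxy-8-{[(2Z)-2-(acetoxymethyl)but-2-enoyl]oxy}-2,10-dihydroxygermacra-3Z,11(13)-dien-12,6-olide (CNP0126757.1) | C=C1C(=O)O[C@H]2[C@H]1[C@H](OC(=O)/C(=C\C)COC(C)=O)C[C@@](C)(O)C[C@@H](O)/C=C(/COC(C)=O)[C@@H]2OC(C)=O | target

## Step count and least certain steps

Total: 21 steps. Longest linear sequence: 18 steps (steps 1–16, 20 and 21); steps 17–19 make the side-chain acid 32.

**Step 14 (key step, proposed new method).** Three selectivities are asked of one flask. The most likely failures are a second allylation of the mono-adduct, oligomerisation or enolisation of the α-oxygenated aldehyde 23 before ring closure, capture of the alkenylchromium by residual dialdehyde instead of the internal formyl group, and erosion of facial selectivity at C7 or C5.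
Fallback with known chemistry: starting from 21, CrCl2 and acrolein in THF should give the vinyl lactone F1 by the usual Barbier allylation/lactonisation, under the same chair and allylic-strain control. OsO4 (cat.)/NaIO4/2,6-lutidine in dioxane–water should then cleave the terminal vinyl group, the iodoalkene and the acrylate being deactivated, to give the lactone aldehyde F2. CrCl2/NiCl2 (cat.) in DMSO at high dilution then closes ring A, and the route is rejoined at 25. Since F2 no longer carries a chromium alkoxide at O6, a chiral sulfonamide ligand on chromium would be used in the ring closure if substrate control at C5 is poor.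

**Step 9.** Facial selectivity in the zinc acetylide addition may be modest for a β-branched aliphatic aldehyde, and enolisation with loss of silanol can compete, because the aldehyde is hindered and β-oxygenated.
Fallback: starting from 13, addition of LiC≡CCO2Me (from 14 and LiN(SiMe3)2, THF, −78 °C) gives 16 mixed with its C8 epimer F3. Dess–Martin oxidation of the mixture gives the alkynyl ketone F4, and transfer hydrogenation with Ru(p-cymene)[(R,R)-TsDPEN] in i-PrOH sets C8 by catalyst control and returns 16.

**Step 20.** Reversible addition of DMAP to the activated enoate can cause Z to E isomerisation and SN2' loss of the allylic acetate, and acylation of the hindered O8 may be slow enough for this to matter.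
Fallback: the acetate is put on last. Silylation of 30 (t-BuMe2SiCl, imidazole) gives the silyl ether ester F5, and LiOH gives the acid F6, which has no allylic leaving group. Yamaguchi esterification of 27 with F6 gives ester F7, and HF·pyridine removes all three silyl groups to give triol F8. Selective acetylation of its primary allylic hydroxyl (AcCl, 2,4,6-collidine, CH2Cl2, −78 °C) gives 35.

**Step 8.** The oxidative cleavage may not discriminate cleanly among three silyl ethers (loss of the tertiary triethylsilyl ether, incomplete conversion of the primary one).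
Fallback: starting from 12, AcOH–THF–H2O removes only the primary triethylsilyl group to give the primary alcohol F9, which Dess–Martin periodinane oxidises to 13.

## Further compounds

F1 | step 14 | vinyl lactone from 21 and acrolein: 6-vinyl-α-methylene-γ-butyrolactone bearing the C8–C4 iodoalkenyl chain (C6 R, C7 S, C8 R, C2 R) | OC/C(I)=C/[C@H](O[Si](C)(C)C(C)(C)C)C[C@](C)(O[Si](CC)(CC)CC)C[C@@H](O[Si](CC)(CC)CC)[C@@H]1[C@@H](C=C)OC(=O)C1=C
F2 | step 14 | lactone aldehyde (C5 formyl on C6 of the α-methylene lactone; C6 S, C7 S) | OC/C(I)=C/[C@H](O[Si](C)(C)C(C)(C)C)C[C@](C)(O[Si](CC)(CC)CC)C[C@@H](O[Si](CC)(CC)CC)[C@@H]1[C@@H](C=O)OC(=O)C1=C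
F3 | step 9 | methyl (4S,6R,8R,9Z)-8-(tert-butyldimethylsilyloxy)-4-hydroxy-10-iodo-11-[(4-methoxybenzyl)oxy]-6-methyl-6-(triethylsilyloxy)undec-9-en-2-ynoate (C8 epimer of 16) | COc1ccc(COC/C(I)=C/[C@H](O[Si](C)(C)C(C)(C)C)C[C@](C)(O[Si](CC)(CC)CC)C[C@H](O)C#CC(=O)OC)cc1
F4 | step 9 | methyl (6S,8R,9Z)-8-(tert-butyldimethylsilyloxy)-10-iodo-11-[(4-methoxybenzyl)oxy]-6-methyl-4-oxo-6-(triethylsilyloxy)undec-9-en-2-ynoate | COc1ccc(COC/C(I)=C/[C@H](O[Si](C)(C)C(C)(C)C)C[C@](C)(O[Si](CC)(CC)CC)CC(=O)C#CC(=O)OC)cc1
F5 | step 20 | methyl (2Z)-2-[(tert-butyldimethylsilyloxy)methyl]but-2-enoate | C/C=C(/CO[Si](C)(C)C(C)(C)C)C(=O)OC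
F6 | step 20 | (2Z)-2-[(tert-butyldimethylsilyloxy)methyl]but-2-enoic acid | C/C=C(/CO[Si](C)(C)C(C)(C)C)C(=O)O
F7 | step 20 | O8 ester of 27 with F6 | C=C1C(=O)O[C@H]2[C@H]1[C@H](OC(=O)/C(=C\C)CO[Si](C)(C)C(C)(C)C)C[C@@](C)(O[Si](CC)(CC)CC)C[C@@H](O[Si](C)(C)C(C)(C)C)/C=C(/COC(C)=O)[C@@H]2OC(C)=O
F8 | step 20 | 5'-deacetyl target (2,10,5'-triol) | C=C1C(=O)O[C@H]2[C@H]1[C@H](OC(=O)/C(=C\C)CO)C[C@@](C)(O)C[C@@H](O)/C=C(/COC(C)=O)[C@@H]2OC(C)=O
F9 | step 8 | (3R,5R,6Z)-5-(tert-butyldimethylsilyloxy)-7-iodo-8-[(4-methoxybenzyl)oxy]-3-methyl-3-(triethylsilyloxy)oct-6-en-1-ol | COc1ccc(COC/C(I)=C/[C@H](O[Si](C)(C)C(C)(C)C)C[C@](C)(O[Si](CC)(CC)CC)CCO)cc1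
A1 | alternative 1 | metathesis diene: lactone with C2 vinyl and C4 isopropenyl-type termini (O5 and O15 acetates, silyl ethers on O2, O8, O10) | C=C[C@H](O[Si](C)(C)C(C)(C)C)C[C@](C)(O[Si](CC)(CC)CC)C[C@@H](O[Si](CC)(CC)CC)[C@@H]1[C@H](OC(=O)C1=C)[C@@H](OC(C)=O)C(=C)COC(C)=O
A2 | alternative 2 | open-chain C6 aldehyde with C5 silyl ether and 2-(bromomethyl)acrylate terminus | O=C[C@@H](O[Si](C)(C)C(C)(C)C)/C(COCc1ccc(OC)cc1)=C\[C@H](O[Si](C)(C)C(C)(C)C)C[C@](C)(O[Si](CC)(CC)CC)C[C@@H](O[Si](CC)(CC)CC)/C=C(/CBr)C(=O)OC
A3 | alternative 3 | 2,5-bridged furanophane lactone (furan carbons = C2 to C5) | C=C1C(=O)O[C@H]2[C@H]1[C@H](O[Si](CC)(CC)CC)C[C@@](C)(O[Si](CC)(CC)CC)Cc1cc(CO[Si](C)(C)C(C)(C)C)c2o1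
A4 | alternative 3 | ring A Z-enedione (C2 and C5 ketones) | C=C1C(=O)O[C@H]2[C@H]1[C@H](O[Si](CC)(CC)CC)C[C@@](C)(O[Si](CC)(CC)CC)CC(=O)/C=C(/CO[Si](C)(C)C(C)(C)C)C2=O
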